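**Retrosynthetic overview**
1. Target 13 ⇒ silyl ether 12 (O-4 unmasked last) ⇒ allylic alcohol 10 + scopoletin 11 (aryl ether C1–O, Mitsunobu).
2. 10 ⇒ enoate 9 (ester reduction) ⇒ diene 7 (Markovnikov hydration of the distal trisubstituted alkene) ⇒ terminal alkene 5 + 2-methylbut-2-ene 6 (cross-metathesis).
3. 5 ⇒ 4 ⇒ key C4–C5 bond: asymmetric allylboration of enal 1 with the allyl unit of 2. This sets the only stereocentre (4R); the E-alkene comes ready-made in 1.
4. Rings: none is built. The coumarin bicycle is bought intact as scopoletin and attached in the penultimate step.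

Assumption: 1, 2, 6, 11 and (+)-Ipc2BOMe are taken as catalogue chemicals; (+)-Ipc2BOMe is the enantiomer made from (−)-α-pinene, COB([C@H]1C[C@H]2C[C@@H]([C@@H]1C)C2(C)C)[C@H]1C[C@H]2C[C@@H]([C@@H]1C)C2(C)C.

**Step 1**
Reactants: 1 ethyl (2E)-3-methyl-4-oxobut-2-enoate; 2 allylmagnesium bromide
Product: 4 ethyl (2E,4R)-4-hydroxy-3-methylhepta-2,6-dienoate, via diisopinocampheylborinate ester 3 (not isolated)
Conditions: (+)-Ipc2BOMe (1.3 equiv), 2 (1.2 equiv), Et2O, 0 °C → rt; then 1, −78 °C, 3 h; then NaBO3·4H2O, THF/H2O, rt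
Reagents that add atoms: none
Why: Brown asymmetric allylboration (carbonyl allylation) through a chair Zimmerman–Traxler transition state, in which the (−)-α-pinene-derived Ipc groups send allyl to the Re face of the aldehyde and set 4R (the mirror-image reagent gives (S)-1-phenylbut-3-en-1-ol from benzaldehyde), while the conjugated ester is inert to the allylborane at −78 °C.

**Step 2**
Reactants: 4 ethyl (2E,4R)-4-hydroxy-3-methylhepta-2,6-dienoate
Product: 5 ethyl (2E,4R)-4-[(tert-butyldimethylsilyl)oxy]-3-methylhepta-2,6-dienoate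
Conditions: TBSOTf, 2,6-lutidine, CH2Cl2, −78 → 0 °C
Reagents that add atoms: tert-butyldimethylsilyl trifluoromethanesulfonate, CC(C)(C)[Si](C)(C)OS(=O)(=O)C(F)(F)F
Why: O-silylation of the secondary allylic alcohol leaves the stereocentre untouched and stops O-4 from cyclising onto C7 in the later oxymercuration and from reacting in the Mitsunobu step.

**Step 3**
Reactants: 5 ethyl (2E,4R)-4-[(tert-butyldimethylsilyl)oxy]-3-methylhepta-2,6-dienoate; 6 2-methylbut-2-ene
Product: 7 ethyl (2E,4R)-4-[(tert-butyldimethylsilyl)oxy]-3,7-dimethylocta-2,6-dienoate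
Conditions: second-generation Grubbs catalyst RuCl2(=CHPh)(PCy3)(H2IMes) (5 mol %), 6 (large excess)/CH2Cl2, 40 °C, sealed tube
Reagents that add atoms: none
Why: olefin cross-metathesis in which only the monosubstituted terminal alkene enters the catalytic cycle and is capped as the isopropylidene by excess 6, the hindered electron-poor trisubstituted enoate alkene and C4 being untouched.

**Step 4**
Reactants: 7 ethyl (2E,4R)-4-[(tert-butyldimethylsilyl)oxy]-3,7-dimethylocta-2,6-dienoate
Product: 9 ethyl (2E,4R)-4-[(tert-butyldimethylsilyl)oxy]-7-hydroxy-3,7-dimethyloct-2-enoate, via alkylmercury acetate 8 (not isolated)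
Conditions: Hg(OAc)2 (1.1 equiv), THF/H2O 1:1, rt; then NaBH4, 3 M aq NaOH, 0 °C, 10 min
Reagents that add atoms: water, O
Why: Markovnikov oxymercuration–demercuration, in which divalent mercury attacks only the electron-rich C6=C7 alkene (the enoate alkene is deactivated, as in the known hydration of geranate esters), water opens the mercurinium ion at the tertiary carbon, and borohydride replaces mercury by hydrogen without touching C4.

**Step 5**
Reactants: 9 ethyl (2E,4R)-4-[(tert-butyldimethylsilyl)oxy]-7-hydroxy-3,7-dimethyloct-2-enoate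
Product: 10 (2E,4R)-4-[(tert-butyldimethylsilyl)oxy]-3,7-dimethyloct-2-ene-1,7-diol
Conditions: i-Bu2AlH (4 equiv), CH2Cl2, −78 → −20 °C; aq potassium sodium tartrate
Reagents that add atoms: none
Why: 1,2-reduction of the α,β-unsaturated ester by the aluminium hydride gives the primary allylic alcohol with the E geometry and the silyl ether intact (one equivalent of hydride is spent on the tertiary OH).

**Step 6**
Reactants: 10 (2E,4R)-4-[(tert-butyldimethylsilyl)oxy]-3,7-dimethyloct-2-ene-1,7-diol; 11 scopoletin (7-hydroxy-6-methoxy-2H-chromen-2-one)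
Product: 12 7-{[(2E,4R)-4-[(tert-butyldimethylsilyl)oxy]-7-hydroxy-3,7-dimethyloct-2-en-1-yl]oxy}-6-methoxy-2H-chromen-2-one
Conditions: PPh3 (1.5 equiv), DIAD (1.5 equiv), THF, 0 °C → rt
Reagents that add atoms: none
Why: Mitsunobu etherification, in which the acidic 7-OH of the coumarin displaces the oxyphosphonium of the primary allylic alcohol by SN2 at C1, the tertiary alcohol being too hindered to be activated and C4 being protected.

**Step 7**
Reactants: 12 7-{[(2E,4R)-4-[(tert-butyldimethylsilyl)oxy]-7-hydroxy-3,7-dimethyloct-2-en-1-yl]oxy}-6-methoxy-2H-chromen-2-one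
Product: 13 7-{[(2E,4R)-4,7-dihydroxy-3,7-dimethyloct-2-en-1-yl]oxy}-6-methoxy-2H-chromen-2-one
Conditions: Bu4NF (3 equiv), AcOH (3 equiv), THF, rt → 40 °C
Reagents that add atoms: none
Why: fluoride-driven desilylation cleaves only the Si–O bond, so C4 keeps its configuration, and the acetic acid buffer protects the coumarin lactone and the allylic aryl ether from base.

**Compound list**
1 | ethyl (2E)-3-methyl-4-oxobut-2-enoate | CCOC(=O)/C=C(\C)C=O | starting material
2 | allylmagnesium bromide | C=CC[Mg]Br | starting material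
3 | ethyl (2E,4R)-4-[(diisopinocampheylboryl)oxy]-3-methylhepta-2,6-dienoate (Ipc groups of the (−)-α-pinene series) | CCOC(=O)/C=C(\C)[C@H](OB([C@H]1C[C@H]2C[C@@H]([C@@H]1C)C2(C)C)[C@H]1C[C@H]2C[C@@H]([C@@H]1C)C2(C)C)CC=C | intermediate
4 | ethyl (2E,4R)-4-hydroxy-3-methylhepta-2,6-dienoate | CCOC(=O)/C=C(\C)[C@H](O)CC=C | intermediate
5 | ethyl (2E,4R)-4-[(tert-butyldimethylsilyl)oxy]-3-methylhepta-2,6-dienoate | CCOC(=O)/C=C(\C)[C@H](O[Si](C)(C)C(C)(C)C)CC=C | intermediate
6 | 2-methylbut-2-ene | CC=C(C)C | starting material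
7 | ethyl (2E,4R)-4-[(tert-butyldimethylsilyl)oxy]-3,7-dimethylocta-2,6-dienoate | CCOC(=O)/C=C(\C)[C@H](O[Si](C)(C)C(C)(C)C)CC=C(C)C | intermediate
8 | ethyl (2E,4R)-6-(acetoxymercurio)-4-[(tert-butyldimethylsilyl)oxy]-7-hydroxy-3,7-dimethyloct-2-enoate, both C6 epimers | CCOC(=O)/C=C(\C)[C@H](O[Si](C)(C)C(C)(C)C)CC([Hg]OC(C)=O)C(C)(C)O | intermediate
9 | ethyl (2E,4R)-4-[(tert-butyldimethylsilyl)oxy]-7-hydroxy-3,7-dimethyloct-2-enoate | CCOC(=O)/C=C(\C)[C@H](O[Si](C)(C)C(C)(C)C)CCC(C)(C)O | intermediate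
10 | (2E,4R)-4-[(tert-butyldimethylsilyl)oxy]-3,7-dimethyloct-2-ene-1,7-diol | OC/C=C(\C)[C@H](O[Si](C)(C)C(C)(C)C)CCC(C)(C)O | intermediate
11 | scopoletin (7-hydroxy-6-methoxy-2H-chromen-2-one) | COc1cc2ccc(=O)oc2cc1O | starting material
12 | 7-{[(2E,4R)-4-[(tert-butyldimethylsilyl)oxy]-7-hydroxy-3,7-dimethyloct-2-en-1-yl]oxy}-6-methoxy-2H-chromen-2-one | COc1cc2ccc(=O)oc2cc1OC/C=C(\C)[C@H](O[Si](C)(C)C(C)(C)C)CCC(C)(C)O | intermediate
13 | 7-{[(2E,4R)-4,7-dihydroxy-3,7-dimethyloct-2-en-1-yl]oxy}-6-methoxy-2H-chromen-2-one | COc1cc2ccc(=O)oc2cc1OC/C=C(\C)[C@H](O)CCC(C)(C)O | target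

**Step count:** 7 steps in total. Longest linear sequence: 7 steps (1 → 13).

**Steps most likely to fail, with fallbacks**

Step 1 (enantioselectivity of the allylboration on this electron-poor enal). The fallback sets out from 1 and comes back at 4. Zinc-mediated Barbier allylation of 1 (allyl bromide, Zn dust, THF/sat. aq NH4Cl, 0 °C → rt) gives racemic ethyl (2E)-4-hydroxy-3-methylhepta-2,6-dienoate F1. Dess–Martin periodinane with NaHCO3 (CH2Cl2, 0 °C) oxidises it to ethyl (2E)-3-methyl-4-oxohepta-2,6-dienoate F2, which is used crude and kept away from base so the allyl ketone does not slip into conjugation. Corey–Bakshi–Shibata reduction with (S)-Me-CBS oxazaborolidine and catecholborane (toluene, −78 °C) then returns 4: the α-methylalkenyl group plays the large substituent, as phenyl does in acetophenone, so hydride delivery gives 4R, and catecholborane does not hydroborate the terminal alkene at this temperature.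

Step 3 (cross-metathesis may stall or give ethylidene/isopropylidene mixtures). The fallback sets out from 5 and comes back at 7. Ozonolysis of 5 (O3, CH2Cl2/MeOH, −78 °C, Sudan red 7B as end-point indicator, then PPh3) cleaves only the terminal alkene, the enoate being far slower, and gives ethyl (2E,4R)-4-[(tert-butyldimethylsilyl)oxy]-3-methyl-6-oxohex-2-enoate F3. Wittig olefination of F3 with isopropylidenetriphenylphosphorane (from isopropyltriphenylphosphonium iodide and n-BuLi, THF, −78 → 0 °C) installs the isopropylidene and returns 7.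

Step 4 (oxymercuration: partial reversion to alkene on demercuration, ester hydrolysis in NaOH, or silyl ether participation). The fallback sets out from 7 and comes back at 10, bypassing 9. mCPBA with NaHCO3 (CH2Cl2, 0 °C) epoxidises only the electron-rich C6=C7 alkene to ethyl (2E,4R)-4-[(tert-butyldimethylsilyl)oxy]-5-(3,3-dimethyloxiran-2-yl)-3-methylpent-2-enoate F4 (both oxirane epimers, which converge later). i-Bu2AlH (CH2Cl2, −78 °C) reduces the ester to (2E,4R)-4-[(tert-butyldimethylsilyl)oxy]-5-(3,3-dimethyloxiran-2-yl)-3-methylpent-2-en-1-ol F5. LiEt3BH (THF, 0 °C → rt) then delivers hydride to the less substituted oxirane carbon, giving the tertiary alcohol 10.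

**Further compounds**
F1 | step 1 | racemic ethyl (2E)-4-hydroxy-3-methylhepta-2,6-dienoate | CCOC(=O)/C=C(\C)C(O)CC=C
F2 | step 1 | ethyl (2E)-3-methyl-4-oxohepta-2,6-dienoate | CCOC(=O)/C=C(\C)C(=O)CC=C
F3 | step 3 | ethyl (2E,4R)-4-[(tert-butyldimethylsilyl)oxy]-3-methyl-6-oxohex-2-enoate | CCOC(=O)/C=C(\C)[C@H](O[Si](C)(C)C(C)(C)C)CC=O
F4 | step 4 | ethyl (2E,4R)-4-[(tert-butyldimethylsilyl)oxy]-5-(3,3-dimethyloxiran-2-yl)-3-methylpent-2-enoate, both oxirane epimers | CCOC(=O)/C=C(\C)[C@H](O[Si](C)(C)C(C)(C)C)CC1OC1(C)C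
F5 | step 4 | (2E,4R)-4-[(tert-butyldimethylsilyl)oxy]-5-(3,3-dimethyloxiran-2-yl)-3-methylpent-2-en-1-ol, both oxirane epimers | OC/C=C(\C)[C@H](O[Si](C)(C)C(C)(C)C)CC1OC1(C)C
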